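**Assumption:** positions are labelled with germacrane numbering (ring C1–C10, lactone carbons C11–C13 with the ring oxygen on C6, exocyclic methylene C14 on C10, acetoxymethyl C15 on C4). In this numbering the target is 6R,7R,8S, with C15 cis to C6 across C4=C5.

## Retrosynthetic overview

1. Target 36 ⇐ oxidation of C2 carbinol 35; the ten-membered ring is closed last, by intramolecular CrCl2-mediated allylation (C1–C2) of allylic bromide/aldehyde 33.
2. Seco chain ⇐ key intermolecular carbonyl allylation (C7–C8) of bromomethyl butenolide 20 with β,γ-unsaturated aldehyde 25; this sets C7 and C8 and turns the butenolide into the α-methylene lactone.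
3. Butenolide 20 ⇐ (R)-enynol 15 by hydroxyl-directed hydroalumination/iodination and carbonylative lactonization; C6 comes from CBS reduction of ynone 14.
4. Ynone 14 ⇐ Z-vinyl iodide 8 (carbomagnesiation of propargyl alcohol fixes the C4=C5 geometry) + ynal 11; aldehyde 25 ⇐ monomethyl itaconate 21.
5. Ring order: butenolide ring first (step 12), ten-membered carbocycle last (step 26).

## Route

**Step 1**
Reactants: 1 prop-2-yn-1-ol
Product: 3 (2Z)-2-(iodomethylidene)pent-4-en-1-ol, via cyclic vinylmagnesium alkoxide 2 (not isolated)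
Conditions: allylMgBr (2.5 equiv), copper iodide CuI (10 mol%), Et2O, 0 °C → rt, 16 h; then I2 (1.3 equiv), THF, −40 → 0 °C; aq. Na2S2O3
Reagents that add atoms: allylmagnesium bromide (C=CC[Mg]Br); iodine (II)
Why: Hydroxyl-directed anti-carbomagnesiation puts the allyl group on the internal alkyne carbon and magnesium on the terminal carbon cis to CH2O in chelate 2, and iodinolysis with retention gives the Z iodide, which fixes C15 cis to the future C6.

**Step 2**
Reactants: 3 (2Z)-2-(iodomethylidene)pent-4-en-1-ol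
Product: 4 1-({[(2Z)-2-(iodomethylidene)pent-4-en-1-yl]oxy}methyl)-4-methoxybenzene
Conditions: NaH (1.2 equiv), 4-methoxybenzyl chloride (1.2 equiv), Bu4NI (5 mol%), THF/DMF, 0 °C → rt
Reagents that add atoms: 4-methoxybenzyl chloride (COc1ccc(CCl)cc1)
Why: Williamson etherification of the primary allylic alkoxide; the vinyl iodide cannot eliminate because C4 carries no hydrogen.

**Step 3**
Reactants: 4 1-({[(2Z)-2-(iodomethylidene)pent-4-en-1-yl]oxy}methyl)-4-methoxybenzene
Product: 6 (3Z)-4-iodo-3-[(4-methoxybenzyloxy)methyl]but-3-enal, via diol 5 (not isolated)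
Conditions: OsO4 (2 mol%), NaIO4 (4 equiv), 2,6-lutidine (2 equiv), 1,4-dioxane/H2O 3:1, rt; crude aldehyde used at once
Reagents that add atoms: osmium tetroxide (O=[Os](=O)(=O)=O); sodium periodate ([Na+].[O-]I(=O)(=O)=O)
Why: Lemieux–Johnson oxidative cleavage is selective for the monosubstituted terminal alkene because the iodo-substituted, allylically oxygenated trisubstituted alkene is electron-poor and hindered.

**Step 4**
Reactants: 6 (3Z)-4-iodo-3-[(4-methoxybenzyloxy)methyl]but-3-enal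
Product: 7 (3Z)-4-iodo-3-[(4-methoxybenzyloxy)methyl]but-3-en-1-ol
Conditions: NaBH4 (1.0 equiv), MeOH, 0 °C, 15 min
Reagents that add atoms: none
Why: Borohydride reduction of the aldehyde is fast at 0 °C and removes the β,γ-unsaturated aldehyde before it can slip into conjugation.

**Step 5**
Reactants: 7 (3Z)-4-iodo-3-[(4-methoxybenzyloxy)methyl]but-3-en-1-ol
Product: 8 tert-butyl{[(3Z)-4-iodo-3-{[(4-methoxybenzyl)oxy]methyl}but-3-en-1-yl]oxy}dimethylsilane
Conditions: TBSCl (1.2 equiv), imidazole (2 equiv), CH2Cl2, rt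
Reagents that add atoms: tert-butyldimethylsilyl chloride (CC(C)(C)[Si](C)(C)Cl)
Why: Standard silylation of a primary alcohol; the silyl group sits on the chain trans to iodine, so no silyl migration is possible in the later vinyllithium.

**Step 6**
Reactants: 1 prop-2-yn-1-ol
Product: 9 triethyl(prop-2-yn-1-yloxy)silane
Conditions: TESCl (1.1 equiv), imidazole (1.5 equiv), CH2Cl2, 0 °C
Reagents that add atoms: chlorotriethylsilane (CC[Si](Cl)(CC)CC)
Why: Standard silylation; the TES group is chosen so that it can later be removed in the presence of the TBS ether.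

**Step 7**
Reactants: 9 triethyl(prop-2-yn-1-yloxy)silane
Product: 11 4-(triethylsilyloxy)but-2-ynal, via lithium acetylide 10 (not isolated)
Conditions: n-BuLi (1.05 equiv), THF, −78 °C; DMF (2 equiv), −78 → 0 °C; reverse quench into cold aq. KH2PO4/MTBE
Reagents that add atoms: N,N-dimethylformamide (CN(C)C=O)
Why: Formylation of a lithium acetylide with DMF; the buffered reverse quench stops dimethylamine from adding to the ynal.

**Step 8**
Reactants: 8 tert-butyl{[(3Z)-4-iodo-3-{[(4-methoxybenzyl)oxy]methyl}but-3-en-1-yl]oxy}dimethylsilane; 11 4-(triethylsilyloxy)but-2-ynal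
Product: 13 rac-(5Z)-8-(tert-butyldimethylsilyloxy)-6-[(4-methoxybenzyloxy)methyl]-1-(triethylsilyloxy)oct-5-en-2-yn-4-ol, via vinyllithium 12 (not isolated)
Conditions: t-BuLi (2.1 equiv), Et2O, −78 °C, 20 min; then 11 (1.2 equiv), −78 °C; H2O quench
Reagents that add atoms: none
Why: Lithium–iodine exchange with retention of alkene geometry followed by 1,2-addition to the ynal; C6 is formed racemic here and corrected in steps 9 and 10.

**Step 9**
Reactants: 13 rac-(5Z)-8-(tert-butyldimethylsilyloxy)-6-[(4-methoxybenzyloxy)methyl]-1-(triethylsilyloxy)oct-5-en-2-yn-4-ol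
Product: 14 (5Z)-8-(tert-butyldimethylsilyloxy)-6-[(4-methoxybenzyloxy)methyl]-1-(triethylsilyloxy)oct-5-en-2-yn-4-one
Conditions: activated MnO2 (20 equiv), CH2Cl2, rt
Reagents that add atoms: none
Why: MnO2 oxidation of a doubly activated (allylic and propargylic) alcohol is neutral and leaves the Z alkene and the silyl ethers alone.

**Step 10**
Reactants: 14 (5Z)-8-(tert-butyldimethylsilyloxy)-6-[(4-methoxybenzyloxy)methyl]-1-(triethylsilyloxy)oct-5-en-2-yn-4-one
Product: 15 (4R,5Z)-8-(tert-butyldimethylsilyloxy)-6-[(4-methoxybenzyloxy)methyl]-1-(triethylsilyloxy)oct-5-en-2-yn-4-ol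
Conditions: (R)-2-methyl-CBS-oxazaborolidine [(3aR)-1-methyl-3,3-diphenyltetrahydro-1H,3H-pyrrolo[1,2-c][1,3,2]oxazaborole] (1.0 equiv), BH3·SMe2 (1.2 equiv), THF, −30 °C; MeOH quench
Reagents that add atoms: none
Why: Corey–Bakshi–Shibata reduction, in which the Z-trisubstituted alkenyl group acts as the large and the alkynyl group as the small substituent, so the (R)-catalyst gives the R carbinol that becomes C6.

**Step 11**
Reactants: 15 (4R,5Z)-8-(tert-butyldimethylsilyloxy)-6-[(4-methoxybenzyloxy)methyl]-1-(triethylsilyloxy)oct-5-en-2-yn-4-ol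
Product: 17 (2Z,4R,5Z)-8-(tert-butyldimethylsilyloxy)-2-iodo-6-[(4-methoxybenzyloxy)methyl]-1-(triethylsilyloxy)octa-2,5-dien-4-ol, via cyclic vinylalanate 16 (not isolated)
Conditions: NaAlH2(OCH2CH2OMe)2 (1.5 equiv), THF, 0 °C → rt, 2 h; then I2 (2.5 equiv) in THF, −78 → 0 °C
Reagents that add atoms: iodine (II)
Why: Hydroxyl-directed trans-hydroalumination delivers hydride to C7 and aluminium to C11 cis to the carbinol, and iodinolysis with retention gives the Z iodide set up for lactonization; C6 is not touched.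

**Step 12**
Reactants: 17 (2Z,4R,5Z)-8-(tert-butyldimethylsilyloxy)-2-iodo-6-[(4-methoxybenzyloxy)methyl]-1-(triethylsilyloxy)octa-2,5-dien-4-ol
Product: 18 (5R)-5-[(1Z)-4-(tert-butyldimethylsilyloxy)-2-[(4-methoxybenzyloxy)methyl]but-1-en-1-yl]-3-[(triethylsilyloxy)methyl]furan-2(5H)-one
Conditions: Pd(PPh3)4 (5 mol%), CO (1 atm), K2CO3 (2 equiv), THF, 25 °C
Reagents that add atoms: carbon monoxide ([C-]#[O+])
Why: Palladium-catalysed carbonylative lactonization inserts CO at the vinyl C–I bond and the cis C6 hydroxyl closes the butenolide; the mild base and room temperature protect the acidic, doubly allylic C6–H.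

**Step 13**
Reactants: 18 (5R)-5-[(1Z)-4-(tert-butyldimethylsilyloxy)-2-[(4-methoxybenzyloxy)methyl]but-1-en-1-yl]-3-[(triethylsilyloxy)methyl]furan-2(5H)-one
Product: 19 (5R)-5-[(1Z)-4-(tert-butyldimethylsilyloxy)-2-[(4-methoxybenzyloxy)methyl]but-1-en-1-yl]-3-(hydroxymethyl)furan-2(5H)-one
Conditions: pyridinium p-toluenesulfonate (0.2 equiv), MeOH/CH2Cl2 1:1, 0 °C
Reagents that add atoms: none
Why: Acid-catalysed methanolysis cleaves a primary TES ether far faster than the primary TBS ether, and the PMB ether and butenolide are inert.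

**Step 14**
Reactants: 19 (5R)-5-[(1Z)-4-(tert-butyldimethylsilyloxy)-2-[(4-methoxybenzyloxy)methyl]but-1-en-1-yl]-3-(hydroxymethyl)furan-2(5H)-one
Product: 20 (5R)-3-(bromomethyl)-5-[(1Z)-4-(tert-butyldimethylsilyloxy)-2-[(4-methoxybenzyloxy)methyl]but-1-en-1-yl]furan-2(5H)-one
Conditions: CBr4 (1.3 equiv), PPh3 (1.3 equiv), CH2Cl2, 0 °C
Reagents that add atoms: carbon tetrabromide (BrC(Br)(Br)Br)
Why: Appel bromination of the primary allylic alcohol is neutral, so the base-sensitive C6 stereocentre is not endangered.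

**Step 15**
Reactants: 21 4-methoxy-2-methylidene-4-oxobutanoic acid (monomethyl itaconate)
Product: 22 methyl 3-(hydroxymethyl)but-3-enoate
Conditions: BH3·SMe2 (1.1 equiv), THF, −10 → 0 °C; MeOH quench
Reagents that add atoms: none
Why: Borane reduces the carboxylic acid chemoselectively in the presence of the methyl ester and faster than it hydroborates the electron-poor alkene.

**Step 16**
Reactants: 22 methyl 3-(hydroxymethyl)but-3-enoate
Product: 23 methyl 3-[(triethylsilyloxy)methyl]but-3-enoate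
Conditions: TESCl (1.1 equiv), imidazole (1.5 equiv), CH2Cl2, 0 °C
Reagents that add atoms: chlorotriethylsilane (CC[Si](Cl)(CC)CC)
Why: Prompt silylation prevents lactonization of the hydroxy ester; imidazole is too weak to move the double bond into conjugation.

**Step 17**
Reactants: 23 methyl 3-[(triethylsilyloxy)methyl]but-3-enoate
Product: 24 3-methylidene-4-(triethylsilyloxy)butan-1-ol
Conditions: i-Bu2AlH (2.3 equiv), CH2Cl2, −78 → 0 °C; aq. potassium sodium tartrate
Reagents that add atoms: none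
Why: Full ester reduction to the alcohol is more dependable than stopping at the labile β,γ-unsaturated aldehyde.

**Step 18**
Reactants: 24 3-methylidene-4-(triethylsilyloxy)butan-1-ol
Product: 25 3-methylidene-4-(triethylsilyloxy)butanal
Conditions: Dess–Martin periodinane (1.2 equiv), NaHCO3, CH2Cl2, 0 °C; used at once
Reagents that add atoms: none
Why: Buffered Dess–Martin oxidation gives the β,γ-unsaturated aldehyde without acid or base that would isomerize it.

**Step 19** (key fragment union)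
Reactants: 20 (5R)-3-(bromomethyl)-5-[(1Z)-4-(tert-butyldimethylsilyloxy)-2-[(4-methoxybenzyloxy)methyl]but-1-en-1-yl]furan-2(5H)-one; 25 3-methylidene-4-(triethylsilyloxy)butanal
Product: 27 (4R,5R)-4-[(1S)-1-hydroxy-3-methylidene-4-(triethylsilyloxy)butyl]-3-methylidene-5-[(1Z)-4-(tert-butyldimethylsilyloxy)-2-[(4-methoxybenzyloxy)methyl]but-1-en-1-yl]oxolan-2-one, via allylchromium reagent 26 (not isolated)
Conditions: CrCl2 (4 equiv), THF, 0 °C → rt; 20 (1.0 equiv) and 25 (1.5 equiv) added together; H2O work-up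
Reagents that add atoms: none
Why: Intermolecular Nozaki–Hiyama (Barbier-type) carbonyl allylation: 26 adds through its γ-carbon C7 in a closed chair transition state on the face anti to the C6 substituent, and because C6 is held trans to the CH2Cr carbon the aldehyde chain is equatorial and the 7,8-anti adduct forms, giving the 6,7-trans lactone with 7R,8S.

**Step 20**
Reactants: 27 (4R,5R)-4-[(1S)-1-hydroxy-3-methylidene-4-(triethylsilyloxy)butyl]-3-methylidene-5-[(1Z)-4-(tert-butyldimethylsilyloxy)-2-[(4-methoxybenzyloxy)methyl]but-1-en-1-yl]oxolan-2-one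
Product: 28 (4R,5R)-4-[(1S)-1-hydroxy-3-methylidene-4-(triethylsilyloxy)butyl]-5-[(1Z)-4-(tert-butyldimethylsilyloxy)-2-(hydroxymethyl)but-1-en-1-yl]-3-methylideneoxolan-2-one
Conditions: DDQ (1.3 equiv), CH2Cl2/pH 7 phosphate buffer 10:1, 0 °C
Reagents that add atoms: none
Why: Oxidative PMB cleavage under buffered, near-neutral conditions leaves both silyl ethers and the α-methylene lactone intact and avoids translactonization to the C8 hydroxyl.

**Step 21**
Reactants: 28 (4R,5R)-4-[(1S)-1-hydroxy-3-methylidene-4-(triethylsilyloxy)butyl]-5-[(1Z)-4-(tert-butyldimethylsilyloxy)-2-(hydroxymethyl)but-1-en-1-yl]-3-methylideneoxolan-2-one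
Product: 29 (4R,5R)-4-[(1S)-1-acetoxy-3-methylidene-4-(triethylsilyloxy)butyl]-5-[(1Z)-2-(acetoxymethyl)-4-(tert-butyldimethylsilyloxy)but-1-en-1-yl]-3-methylideneoxolan-2-one
Conditions: Ac2O (4 equiv), pyridine, DMAP (5 mol%), CH2Cl2, 0 °C
Reagents that add atoms: acetic anhydride (CC(=O)OC(C)=O)
Why: One acylation installs both acetates of the target (C8 and C15) and locks the lactone on the C6 oxygen.

**Step 22**
Reactants: 29 (4R,5R)-4-[(1S)-1-acetoxy-3-methylidene-4-(triethylsilyloxy)butyl]-5-[(1Z)-2-(acetoxymethyl)-4-(tert-butyldimethylsilyloxy)but-1-en-1-yl]-3-methylideneoxolan-2-one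
Product: 30 (4R,5R)-4-[(1S)-1-acetoxy-4-hydroxy-3-methylidenebutyl]-5-[(1Z)-2-(acetoxymethyl)-4-(tert-butyldimethylsilyloxy)but-1-en-1-yl]-3-methylideneoxolan-2-one
Conditions: pyridinium p-toluenesulfonate (0.2 equiv), MeOH/CH2Cl2 1:1, 0 °C
Reagents that add atoms: none
Why: Selective acidic methanolysis of the primary TES ether in the presence of the primary TBS ether; the acetates survive the short, cold exposure.

**Step 23**
Reactants: 30 (4R,5R)-4-[(1S)-1-acetoxy-4-hydroxy-3-methylidenebutyl]-5-[(1Z)-2-(acetoxymethyl)-4-(tert-butyldimethylsilyloxy)but-1-en-1-yl]-3-methylideneoxolan-2-one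
Product: 31 (4R,5R)-4-[(1S)-1-acetoxy-4-bromo-3-methylidenebutyl]-5-[(1Z)-2-(acetoxymethyl)-4-(tert-butyldimethylsilyloxy)but-1-en-1-yl]-3-methylideneoxolan-2-one
Conditions: CBr4 (1.3 equiv), PPh3 (1.3 equiv), CH2Cl2, 0 °C
Reagents that add atoms: carbon tetrabromide (BrC(Br)(Br)Br)
Why: Appel bromination of the only free (primary allylic) alcohol under neutral conditions.

**Step 24**
Reactants: 31 (4R,5R)-4-[(1S)-1-acetoxy-4-bromo-3-methylidenebutyl]-5-[(1Z)-2-(acetoxymethyl)-4-(tert-butyldimethylsilyloxy)but-1-en-1-yl]-3-methylideneoxolan-2-one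
Product: 32 (4R,5R)-4-[(1S)-1-acetoxy-4-bromo-3-methylidenebutyl]-5-[(1Z)-2-(acetoxymethyl)-4-hydroxybut-1-en-1-yl]-3-methylideneoxolan-2-one
Conditions: HF·pyridine, THF, 0 °C
Reagents that add atoms: none
Why: Acidic fluoride desilylation removes the primary TBS group without a nucleophile that could displace the allylic bromide or cleave the acetates.

**Step 25**
Reactants: 32 (4R,5R)-4-[(1S)-1-acetoxy-4-bromo-3-methylidenebutyl]-5-[(1Z)-2-(acetoxymethyl)-4-hydroxybut-1-en-1-yl]-3-methylideneoxolan-2-one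
Product: 33 (4R,5R)-4-[(1S)-1-acetoxy-4-bromo-3-methylidenebutyl]-5-[(1Z)-2-(acetoxymethyl)-4-oxobut-1-en-1-yl]-3-methylideneoxolan-2-one
Conditions: Dess–Martin periodinane (1.3 equiv), NaHCO3, CH2Cl2, 0 °C; used at once
Reagents that add atoms: none
Why: Buffered Dess–Martin oxidation gives the C2 aldehyde without moving the C4=C5 bond into conjugation and without touching the allylic bromide.

**Step 26**
Reactants: 33 (4R,5R)-4-[(1S)-1-acetoxy-4-bromo-3-methylidenebutyl]-5-[(1Z)-2-(acetoxymethyl)-4-oxobut-1-en-1-yl]-3-methylideneoxolan-2-one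
Product: 35 (6R,7R,8S)-8,15-diacetoxy-2-hydroxygermacra-4,10(14),11(13)-trien-12,6-olide (both C2 epimers), via allylchromium aldehyde 34 (not isolated)
Conditions: CrCl2 (10 equiv), THF, rt; 33 added by syringe pump over 10 h (final 2 mM)
Reagents that add atoms: none
Why: Intramolecular Nozaki–Hiyama–Kishi allylation closes the ten-membered ring; the 2-substituted allylchromium gives the ring CH2 plus exocyclic methylene whichever terminus attacks, and the new C2 stereocentre is removed in step 27.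

**Step 27**
Reactants: 35 (6R,7R,8S)-8,15-diacetoxy-2-hydroxygermacra-4,10(14),11(13)-trien-12,6-olide
Product: 36 (6R,7R,8S)-8,15-diacetoxy-2-oxogermacra-4,10(14),11(13)-trien-12,6-olide (target)
Conditions: Dess–Martin periodinane (1.5 equiv), NaHCO3, CH2Cl2, 0 °C; neutral work-up, chromatography on buffered silica
Reagents that add atoms: none
Why: Buffered Dess–Martin oxidation converts both C2 epimers into the ketone without the acid or base that would pull either β,γ-double bond into conjugation.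

## Compound list

1 | prop-2-yn-1-ol | C#CCO | starting material
2 | 4-allyl-2,5-dihydro-1,2-oxamagnesole (Mg on the vinyl carbon, cis to CH2O) | C=CCC1=C[Mg]OC1 | intermediate
3 | (2Z)-2-(iodomethylidene)pent-4-en-1-ol | OC/C(CC=C)=C\I | intermediate
4 | 1-({[(2Z)-2-(iodomethylidene)pent-4-en-1-yl]oxy}methyl)-4-methoxybenzene | COc1ccc(COC/C(CC=C)=C\I)cc1 | intermediate
5 | (4Z)-5-iodo-4-[(4-methoxybenzyloxy)methyl]pent-4-ene-1,2-diol (racemic) | COc1ccc(COC/C(CC(O)CO)=C\I)cc1 | intermediate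
6 | (3Z)-4-iodo-3-[(4-methoxybenzyloxy)methyl]but-3-enal | COc1ccc(COC/C(CC=O)=C\I)cc1 | intermediate
7 | (3Z)-4-iodo-3-[(4-methoxybenzyloxy)methyl]but-3-en-1-ol | COc1ccc(COC/C(CCO)=C\I)cc1 | intermediate
8 | tert-butyl{[(3Z)-4-iodo-3-{[(4-methoxybenzyl)oxy]methyl}but-3-en-1-yl]oxy}dimethylsilane | COc1ccc(COC/C(CCO[Si](C)(C)C(C)(C)C)=C\I)cc1 | intermediate
9 | triethyl(prop-2-yn-1-yloxy)silane | C#CCO[Si](CC)(CC)CC | intermediate
10 | [3-(triethylsilyloxy)prop-1-yn-1-yl]lithium | [Li]C#CCO[Si](CC)(CC)CC | intermediate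
11 | 4-(triethylsilyloxy)but-2-ynal | O=CC#CCO[Si](CC)(CC)CC | intermediate
12 | (Z)-vinyllithium from 8 (Li in place of I) | COc1ccc(COC/C(CCO[Si](C)(C)C(C)(C)C)=C\[Li])cc1 | intermediate
13 | rac-(5Z)-8-(tert-butyldimethylsilyloxy)-6-[(4-methoxybenzyloxy)methyl]-1-(triethylsilyloxy)oct-5-en-2-yn-4-ol | COc1ccc(COC/C(CCO[Si](C)(C)C(C)(C)C)=C\C(O)C#CCO[Si](CC)(CC)CC)cc1 | intermediate
14 | (5Z)-8-(tert-butyldimethylsilyloxy)-6-[(4-methoxybenzyloxy)methyl]-1-(triethylsilyloxy)oct-5-en-2-yn-4-one | COc1ccc(COC/C(CCO[Si](C)(C)C(C)(C)C)=C\C(=O)C#CCO[Si](CC)(CC)CC)cc1 | intermediate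
15 | (4R,5Z)-8-(tert-butyldimethylsilyloxy)-6-[(4-methoxybenzyloxy)methyl]-1-(triethylsilyloxy)oct-5-en-2-yn-4-ol | COc1ccc(COC/C(CCO[Si](C)(C)C(C)(C)C)=C\[C@@H](O)C#CCO[Si](CC)(CC)CC)cc1 | intermediate
16 | sodium 2,2-bis(2-methoxyethoxy)-2,5-dihydro-1,2-oxaaluminol-2-uide from 15 (Al on C11, ring O on C6) | [Na+].COCCO[Al-]1(OCCOC)O[C@H](/C=C(\COCc2ccc(OC)cc2)CCO[Si](C)(C)C(C)(C)C)C=C1CO[Si](CC)(CC)CC | intermediate
17 | (2Z,4R,5Z)-8-(tert-butyldimethylsilyloxy)-2-iodo-6-[(4-methoxybenzyloxy)methyl]-1-(triethylsilyloxy)octa-2,5-dien-4-ol | COc1ccc(COC/C(CCO[Si](C)(C)C(C)(C)C)=C\[C@@H](O)/C=C(\I)CO[Si](CC)(CC)CC)cc1 | intermediate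
18 | (5R)-5-[(1Z)-4-(tert-butyldimethylsilyloxy)-2-[(4-methoxybenzyloxy)methyl]but-1-en-1-yl]-3-[(triethylsilyloxy)methyl]furan-2(5H)-one | COc1ccc(COC/C(CCO[Si](C)(C)C(C)(C)C)=C\[C@H]2OC(=O)C(CO[Si](CC)(CC)CC)=C2)cc1 | intermediate
19 | (5R)-5-[(1Z)-4-(tert-butyldimethylsilyloxy)-2-[(4-methoxybenzyloxy)methyl]but-1-en-1-yl]-3-(hydroxymethyl)furan-2(5H)-one | COc1ccc(COC/C(CCO[Si](C)(C)C(C)(C)C)=C\[C@H]2OC(=O)C(CO)=C2)cc1 | intermediate
20 | (5R)-3-(bromomethyl)-5-[(1Z)-4-(tert-butyldimethylsilyloxy)-2-[(4-methoxybenzyloxy)methyl]but-1-en-1-yl]furan-2(5H)-one | COc1ccc(COC/C(CCO[Si](C)(C)C(C)(C)C)=C\[C@H]2OC(=O)C(CBr)=C2)cc1 | intermediate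
21 | 4-methoxy-2-methylidene-4-oxobutanoic acid (monomethyl itaconate) | COC(=O)CC(=C)C(=O)O | starting material
22 | methyl 3-(hydroxymethyl)but-3-enoate | COC(=O)CC(=C)CO | intermediate
23 | methyl 3-[(triethylsilyloxy)methyl]but-3-enoate | COC(=O)CC(=C)CO[Si](CC)(CC)CC | intermediate
24 | 3-methylidene-4-(triethylsilyloxy)butan-1-ol | OCCC(=C)CO[Si](CC)(CC)CC | intermediate
25 | 3-methylidene-4-(triethylsilyloxy)butanal | O=CCC(=C)CO[Si](CC)(CC)CC | intermediate
26 | allylchromium dichloride from 20 (CrCl2 in place of Br) | COc1ccc(COC/C(CCO[Si](C)(C)C(C)(C)C)=C\[C@H]2OC(=O)C(C[Cr](Cl)Cl)=C2)cc1 | intermediate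
27 | (4R,5R)-4-[(1S)-1-hydroxy-3-methylidene-4-(triethylsilyloxy)butyl]-3-methylidene-5-[(1Z)-4-(tert-butyldimethylsilyloxy)-2-[(4-methoxybenzyloxy)methyl]but-1-en-1-yl]oxolan-2-one | COc1ccc(COC/C(CCO[Si](C)(C)C(C)(C)C)=C\[C@H]2OC(=O)C(=C)[C@@H]2[C@@H](O)CC(=C)CO[Si](CC)(CC)CC)cc1 | intermediate
28 | (4R,5R)-4-[(1S)-1-hydroxy-3-methylidene-4-(triethylsilyloxy)butyl]-5-[(1Z)-4-(tert-butyldimethylsilyloxy)-2-(hydroxymethyl)but-1-en-1-yl]-3-methylideneoxolan-2-one | OC/C(CCO[Si](C)(C)C(C)(C)C)=C\[C@H]1OC(=O)C(=C)[C@@H]1[C@@H](O)CC(=C)CO[Si](CC)(CC)CC | intermediate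
29 | (4R,5R)-4-[(1S)-1-acetoxy-3-methylidene-4-(triethylsilyloxy)butyl]-5-[(1Z)-2-(acetoxymethyl)-4-(tert-butyldimethylsilyloxy)but-1-en-1-yl]-3-methylideneoxolan-2-one | CC(=O)OC/C(CCO[Si](C)(C)C(C)(C)C)=C\[C@H]1OC(=O)C(=C)[C@@H]1[C@@H](OC(C)=O)CC(=C)CO[Si](CC)(CC)CC | intermediate
30 | (4R,5R)-4-[(1S)-1-acetoxy-4-hydroxy-3-methylidenebutyl]-5-[(1Z)-2-(acetoxymethyl)-4-(tert-butyldimethylsilyloxy)but-1-en-1-yl]-3-methylideneoxolan-2-one | CC(=O)OC/C(CCO[Si](C)(C)C(C)(C)C)=C\[C@H]1OC(=O)C(=C)[C@@H]1[C@@H](OC(C)=O)CC(=C)CO | intermediate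
31 | (4R,5R)-4-[(1S)-1-acetoxy-4-bromo-3-methylidenebutyl]-5-[(1Z)-2-(acetoxymethyl)-4-(tert-butyldimethylsilyloxy)but-1-en-1-yl]-3-methylideneoxolan-2-one | CC(=O)OC/C(CCO[Si](C)(C)C(C)(C)C)=C\[C@H]1OC(=O)C(=C)[C@@H]1[C@@H](OC(C)=O)CC(=C)CBr | intermediate
32 | (4R,5R)-4-[(1S)-1-acetoxy-4-bromo-3-methylidenebutyl]-5-[(1Z)-2-(acetoxymethyl)-4-hydroxybut-1-en-1-yl]-3-methylideneoxolan-2-one | CC(=O)OC/C(CCO)=C\[C@H]1OC(=O)C(=C)[C@@H]1[C@@H](OC(C)=O)CC(=C)CBr | intermediate
33 | (4R,5R)-4-[(1S)-1-acetoxy-4-bromo-3-methylidenebutyl]-5-[(1Z)-2-(acetoxymethyl)-4-oxobut-1-en-1-yl]-3-methylideneoxolan-2-one | CC(=O)OC/C(CC=O)=C\[C@H]1OC(=O)C(=C)[C@@H]1[C@@H](OC(C)=O)CC(=C)CBr | intermediate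
34 | allylchromium dichloride from 33 (CrCl2 in place of Br) | CC(=O)OC/C(CC=O)=C\[C@H]1OC(=O)C(=C)[C@@H]1[C@@H](OC(C)=O)CC(=C)C[Cr](Cl)Cl | intermediate
35 | (6R,7R,8S)-8,15-diacetoxy-2-hydroxygermacra-4,10(14),11(13)-trien-12,6-olide (C2 epimers) | C=C1CC(O)C/C(COC(C)=O)=C/[C@H]2OC(=O)C(=C)[C@@H]2[C@@H](OC(C)=O)C1 | intermediate
36 | (6R,7R,8S)-8,15-diacetoxy-2-oxogermacra-4,10(14),11(13)-trien-12,6-olide | C=C1CC(=O)C/C(COC(C)=O)=C/[C@H]2OC(=O)C(=C)[C@@H]2[C@@H](OC(C)=O)C1 | target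

## Step count and risks

Total step count: 27. Longest linear sequence: 21 steps (steps 1–5, 8–14 and 19–27, from prop-2-yn-1-ol).

The three steps most likely to fail:

**Step 26 (ten-membered ring closure).** Oligomerization or a strained transition state could defeat the chromium-mediated closure. The fallback sets out from bromide 20 and comes back at 35, replacing the allyl halide by a carbonyl-ene ring closure that needs no bromide. Dess–Martin oxidation of commercial 3-methylbut-3-en-1-ol gives 3-methylbut-3-enal F5. This is coupled with 20 under the conditions of step 19 to give the isopropenyl adduct F6. DDQ gives diol F7, Ac2O/pyridine gives diacetate F8, HF·pyridine gives primary alcohol F9, and Dess–Martin oxidation gives aldehyde F10. Me2AlCl (CH2Cl2, −78 °C, 1 mM) then closes the ring by an intramolecular carbonyl-ene reaction in which the methyl group on C10 gives up the hydrogen, delivering 35.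

**Step 19 (key allylation).** The labile aldehyde 25 may force a change of metal (Zn in THF/aq. NH4Cl or In in THF/H2O), and the C8 configuration may then come out wrong or mixed. The fallback sets out from 20 and 25 and comes back at 29, setting C8 by inversion after the coupling instead of in it. The 8-epi adduct F2 is treated with PPh3, diisopropyl azodicarboxylate and AcOH (Mitsunobu esterification), which inverts C8 and installs its acetate to give the 8-acetate F3. DDQ frees the C15 hydroxyl to give the hydroxy acetate F4, and Ac2O/pyridine gives 29.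

**Step 10 (CBS reduction of the cross-conjugated enynone).** Alkenyl/alkynyl discrimination may be insufficient. The fallback sets out from vinyl iodide 8 and comes back at 15, forming C6 in an enantioselective C–C bond formation instead of a reduction. Lithium–iodine exchange (t-BuLi) and trapping with DMF gives (2Z)-5-(tert-butyldimethylsilyloxy)-3-[(4-methoxybenzyloxy)methyl]pent-2-enal F1. Addition of alkyne 9 to F1 with Me2Zn and the ProPhenol ligand (2,6-bis{[2-(hydroxydiphenylmethyl)pyrrolidin-1-yl]methyl}-4-methylphenol) in toluene gives 15 without passing through 13 and 14. I have not committed to the ligand enantiomer; it is chosen by matching the Mosher ester of the product against 15.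

## Further compounds

F1 | step 10 | (2Z)-5-(tert-butyldimethylsilyloxy)-3-[(4-methoxybenzyloxy)methyl]pent-2-enal | COc1ccc(COC/C(CCO[Si](C)(C)C(C)(C)C)=C\C=O)cc1
F2 | step 19 | (4R,5R)-4-[(1R)-1-hydroxy-3-methylidene-4-(triethylsilyloxy)butyl]-3-methylidene-5-[(1Z)-4-(tert-butyldimethylsilyloxy)-2-[(4-methoxybenzyloxy)methyl]but-1-en-1-yl]oxolan-2-one (C8 epimer of 27) | COc1ccc(COC/C(CCO[Si](C)(C)C(C)(C)C)=C\[C@H]2OC(=O)C(=C)[C@@H]2[C@H](O)CC(=C)CO[Si](CC)(CC)CC)cc1
F3 | step 19 | (4R,5R)-4-[(1S)-1-acetoxy-3-methylidene-4-(triethylsilyloxy)butyl]-3-methylidene-5-[(1Z)-4-(tert-butyldimethylsilyloxy)-2-[(4-methoxybenzyloxy)methyl]but-1-en-1-yl]oxolan-2-one | COc1ccc(COC/C(CCO[Si](C)(C)C(C)(C)C)=C\[C@H]2OC(=O)C(=C)[C@@H]2[C@@H](OC(C)=O)CC(=C)CO[Si](CC)(CC)CC)cc1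
F4 | step 19 | (4R,5R)-4-[(1S)-1-acetoxy-3-methylidene-4-(triethylsilyloxy)butyl]-5-[(1Z)-4-(tert-butyldimethylsilyloxy)-2-(hydroxymethyl)but-1-en-1-yl]-3-methylideneoxolan-2-one | OC/C(CCO[Si](C)(C)C(C)(C)C)=C\[C@H]1OC(=O)C(=C)[C@@H]1[C@@H](OC(C)=O)CC(=C)CO[Si](CC)(CC)CC
F5 | step 26 | 3-methylbut-3-enal | O=CCC(C)=C
F6 | step 26 | (4R,5R)-4-[(1S)-1-hydroxy-3-methylbut-3-en-1-yl]-3-methylidene-5-[(1Z)-4-(tert-butyldimethylsilyloxy)-2-[(4-methoxybenzyloxy)methyl]but-1-en-1-yl]oxolan-2-one | COc1ccc(COC/C(CCO[Si](C)(C)C(C)(C)C)=C\[C@H]2OC(=O)C(=C)[C@@H]2[C@@H](O)CC(C)=C)cc1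
F7 | step 26 | (4R,5R)-4-[(1S)-1-hydroxy-3-methylbut-3-en-1-yl]-5-[(1Z)-4-(tert-butyldimethylsilyloxy)-2-(hydroxymethyl)but-1-en-1-yl]-3-methylideneoxolan-2-one | OC/C(CCO[Si](C)(C)C(C)(C)C)=C\[C@H]1OC(=O)C(=C)[C@@H]1[C@@H](O)CC(C)=C
F8 | step 26 | (4R,5R)-4-[(1S)-1-acetoxy-3-methylbut-3-en-1-yl]-5-[(1Z)-2-(acetoxymethyl)-4-(tert-butyldimethylsilyloxy)but-1-en-1-yl]-3-methylideneoxolan-2-one | CC(=O)OC/C(CCO[Si](C)(C)C(C)(C)C)=C\[C@H]1OC(=O)C(=C)[C@@H]1[C@@H](OC(C)=O)CC(C)=C
F9 | step 26 | (4R,5R)-4-[(1S)-1-acetoxy-3-methylbut-3-en-1-yl]-5-[(1Z)-2-(acetoxymethyl)-4-hydroxybut-1-en-1-yl]-3-methylideneoxolan-2-one | CC(=O)OC/C(CCO)=C\[C@H]1OC(=O)C(=C)[C@@H]1[C@@H](OC(C)=O)CC(C)=C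
F10 | step 26 | (4R,5R)-4-[(1S)-1-acetoxy-3-methylbut-3-en-1-yl]-5-[(1Z)-2-(acetoxymethyl)-4-oxobut-1-en-1-yl]-3-methylideneoxolan-2-one | CC(=O)OC/C(CC=O)=C\[C@H]1OC(=O)C(=C)[C@@H]1[C@@H](OC(C)=O)CC(C)=C
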